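The larch run still held 25.4% of its starting material at 20.0 min. I read that leftover as a reagent bill: each equivalent of starting material or second substrate takes one of reagent, and larch's cover, reagent charged over that bill, was 0.781, less than one, which makes reagent the limiting reagent there.

| flask | starting material | second substrate | reagent | free catalyst | remark | time |
|---|---|---|---|---|---|---|
| birch | 5 mM | 1.4 equiv | 2.5 equiv | 15 mol% | run made earlier |  |
| larch | 5 mM | 2.2 equiv | 2.5 equiv | 15 mol% | run made earlier |  |
| alder | 5 mM | 1 equiv | 2.5 equiv | 30 mol% | run made earlier |  |
| flask | 5.0 mM | 1.00 equiv | 2.50 equiv | 15 mol% |  | 25 min |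

| run | time / min | target / % | starting material / % |
|---|---|---|---|
| birch | 0.200 | 18.7 | 69.3 |
| birch | 0.417 | 21.7 | 47.6 |
| birch | 1.00 | 14.0 | 20.6 |
| birch | 2.00 | 7.5 | 6.3 |
| birch | 4.00 | 6.3 | 0.6 |
| birch | 10.0 | 6.3 | 0.2 |
| birch | 20.0 | 5.5 | 0 |
| larch | 0.200 | 15.0 | 75.3 |
| larch | 0.417 | 17.3 | 58.0 |
| larch | 1.00 | 8.8 | 35.5 |
| larch | 2.00 | 5.0 | 26.4 |
| larch | 4.00 | 2.6 | 26.8 |
| larch | 10.0 | 5.3 | 24.7 |
| larch | 20.0 | 3.0 | 25.4 |
| alder | 0.200 | 35.9 | 43.6 |
| alder | 0.667 | 21.0 | 6.3 |
| alder | 2.00 | 4.4 | 0 |
| alder | 6.00 | 6.3 | 0.5 |
| alder | 20.0 | 6.6 | 0 |

(readings scatter by 1 percentage point)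

- what was read earlier has a scatter of 1 percentage point, one standard deviation
- candidate steps: reagent + catalyst intermediate A -> free catalyst + target; second substrate + free catalyst <-> catalyst intermediate B; starting material + free catalyst <-> catalyst intermediate A; reagent + catalyst intermediate B -> free catalyst + second product; target <-> isomer of the product

1. the best time, 25 min at the latest, for target
2. the amount of target, in percent of the starting material charged, at that time

My rule of thumb was two first-order steps in series: starting material to target at k, target to isomer of the product at λ. In alder's first reading, target over starting material was 0.823 and k·t was 0.830. The series makes those two equal when k equals λ, so I took both as 4.15 /min in alder. The flask has alder's charges with half the catalyst. Taking k proportional to loading and λ as unchanged by loading, I carried one number, r = 0.500, the rate ratio, k of the flask over λ: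

peak of target = r to the power one over (one minus r) = 25.0%

best time = ln(one over r) over λ(one minus r) = 0.334 min

The border is the cover. The flask's is 1.25, above one, so I expected no stall like larch's.

The forecast gave 0.33 min (0.26 min to 0.42 min) and 25% (22.5% to 27.5%), from its own picture: “two substrates compete for one catalyst, and the target then relaxes to its isomer”.

The flask gave 24.4% at 0.357 min.

    reagent + catalyst intermediate A → free catalyst + target (k = 180 /M/s)
    second substrate + free catalyst ⇌ catalyst intermediate B (K = 590 /M, k = 140 /M/s)
    starting material + free catalyst ⇌ catalyst intermediate A (K = 170 /M, k = 100 /M/s)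
    reagent + catalyst intermediate B → free catalyst + second product (k = 68.0 /M/s)
    target ⇌ isomer of the product (K = 17.0, k = 0.0720 /s)

Against that, r had given 25.0% at 0.334 min. For a neighbouring flask, charged with 1.50 equiv of reagent, I set k proportional to [reagent], so r becomes 0.300 and the peak 17.9%; that neighbour gave 17.7%. Its cover is 0.750, below one, and at 25.0 min that neighbour held reagent at 0% of its charge and 26% of its starting material, unbound.

The earlier runs and the new flask are simulated with made-up constants; the scatter is artificial.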